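The route rests on disconnecting the O1–C8a bond of unit A, the 3-aryloxy-7-hydroxycoumarin. Without O1, the benzene ring of unit A is a 4-oxy-3,5-dimethoxyphenyl group whose two ortho CH carbons (future C5 and C8a) are equivalent, so dehydrogenative lactonization of a sinapic-type acid can give only one coumarin. In one photocatalytic operation the acrylic acid is isomerized and its carboxylate oxygen is bonded to that ortho carbon, closing the pyranone ring with the isofraxidin ether (unit B) already fixed on C3. The precursor is the 4-O-acetyl alpha-(isofraxidin-7-yloxy)sinapic acid, made by Perkin condensation.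

Key step: step 4

Remark on the chemistry: in the (Z)-acid 8 the carboxyl group is trans to the aryl ring (the normal Perkin outcome), so the key step must include a geometric isomerization. A tert-butyl ester and an acid-catalysed final deacetylation are chosen so that neither coumarin lactone meets aqueous base or ammonia.

Step 1
Reactants: 1 isofraxidin (7-hydroxy-6,8-dimethoxy-2H-chromen-2-one); 2 tert-butyl bromoacetate
Product: 3 tert-butyl 2-[(6,8-dimethoxy-2-oxo-2H-chromen-7-yl)oxy]acetate
Conditions: K2CO3, DMF, 50 °C
Reagents that add atoms: none
Why: Williamson ether synthesis, in which the acidic 7-OH (a vinylogous acid through the lactone) is deprotonated by anhydrous carbonate and its phenoxide displaces bromide from the activated alpha-bromo ester by SN2 while the lactone stays closed.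

Step 2
Reactants: 3 tert-butyl 2-[(6,8-dimethoxy-2-oxo-2H-chromen-7-yl)oxy]acetate
Product: 4 2-[(6,8-dimethoxy-2-oxo-2H-chromen-7-yl)oxy]acetic acid
Conditions: TFA, CH2Cl2, 0 °C to rt
Reagents that add atoms: none
Why: Acidolysis of the tert-butyl ester (loss of the tert-butyl cation as isobutene) should free the carboxylic acid under conditions to which the coumarin lactone and the aryl ethers are inert.

Step 3
Reactants: 4 2-[(6,8-dimethoxy-2-oxo-2H-chromen-7-yl)oxy]acetic acid; 5 syringaldehyde (4-hydroxy-3,5-dimethoxybenzaldehyde)
Product: 8 (Z)-3-(4-acetoxy-3,5-dimethoxyphenyl)-2-[(6,8-dimethoxy-2-oxo-2H-chromen-7-yl)oxy]acrylic acid (carboxyl trans to the aryl ring), via 4-acetoxy-3,5-dimethoxybenzaldehyde 6 (not isolated), via mixed acetic anhydride 7 (not isolated)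
Conditions: Ac2O, Et3N, 110 °C; then H2O, dilute HCl
Reagents that add atoms: acetic anhydride, CC(=O)OC(C)=O
Why: Perkin (Oglialoro) condensation, in which acetic anhydride acetylates the phenol of 5 and turns 4 into its C–H acidic mixed anhydride 7, whose amine-generated enolate adds to aldehyde 6 before acetate elimination and aqueous work-up deliver the acrylic acid with the carboxyl group trans to the aryl ring, a geometry that need not be pure because step 4 equilibrates it.

Step 4
Reactants: 8 (Z)-3-(4-acetoxy-3,5-dimethoxyphenyl)-2-[(6,8-dimethoxy-2-oxo-2H-chromen-7-yl)oxy]acrylic acid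
Product: 10 7-acetoxy-3-[(6,8-dimethoxy-2-oxo-2H-chromen-7-yl)oxy]-6,8-dimethoxy-2H-chromen-2-one, via (E)-acrylic acid 9 (not isolated)
Conditions: riboflavin tetraacetate (10 mol %), O2 (1 atm), blue LEDs (ca. 450 nm), MeCN/MeOH 1:1, rt
Reagents that add atoms: none
Why: Triplet riboflavin tetraacetate should first transfer energy to the acrylic acid chromophore and interconvert 8 with its geometric isomer 9, in which the carboxyl group lies cis to the aryl ring; the excited flavin then removes one electron from the acetoxy-dimethoxy-styryl enol ether, the carboxylate adds to the ortho carbon of the radical cation, and a second oxidation with loss of the ortho proton rearomatizes while O2 reoxidizes the reduced flavin to give H2O2. The closest known reaction type is the flavin-photocatalysed (or anodic) dehydrogenative lactonization of cinnamic acids and biaryl-2-carboxylic acids to coumarins and benzocoumarins. The pyranone ring of unit A closes in a 6-endo-trig mode by O1–C8a bond formation at the ortho carbon, in preference to 5-exo attack at the ipso carbon, which would give a spirolactone that cannot rearomatize. No stereocentre is formed, and a favourable photostationary state is not required because only isomer 9 can cyclize and its irreversible consumption drains the equilibrium. Regioselectivity is secured by the local symmetry of the 4-acetoxy-3,5-dimethoxyphenyl ring, whose two ortho CH carbons are equivalent and each lie para to one methoxy group and ortho to the other, where the radical cation carries most of its spin and charge. Oxidation at this ring and not at unit B is expected because the isofraxidin coumarin is an electron-poor, lactone-conjugated arene with no carboxylate within reach, while the aryl acetate keeps the future 7-oxygen from phenol oxidation to a quinone methide.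

Step 5
Reactants: 10 7-acetoxy-3-[(6,8-dimethoxy-2-oxo-2H-chromen-7-yl)oxy]-6,8-dimethoxy-2H-chromen-2-one
Product: 11 7-hydroxy-3-[(6,8-dimethoxy-2-oxo-2H-chromen-7-yl)oxy]-6,8-dimethoxy-2H-chromen-2-one (target CNP0278842.0)
Conditions: HCl (1.25 M in MeOH), THF, 40 °C
Reagents that add atoms: none
Why: Acid-catalysed transesterification (methanolysis) of the aryl acetate should release the 7-OH as methyl acetate, while both coumarin lactones, which stay closed under acid, and the C3–O–C7' vinyl aryl ether, which resists protonation at C4, remain intact.

Compound list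
1 | isofraxidin (7-hydroxy-6,8-dimethoxy-2H-chromen-2-one) | COc1cc2ccc(=O)oc2c(OC)c1O | starting material
2 | tert-butyl bromoacetate | CC(C)(C)OC(=O)CBr | starting material
3 | tert-butyl 2-[(6,8-dimethoxy-2-oxo-2H-chromen-7-yl)oxy]acetate | COc1cc2ccc(=O)oc2c(OC)c1OCC(=O)OC(C)(C)C | intermediate
4 | 2-[(6,8-dimethoxy-2-oxo-2H-chromen-7-yl)oxy]acetic acid | COc1cc2ccc(=O)oc2c(OC)c1OCC(O)=O | intermediate
5 | syringaldehyde (4-hydroxy-3,5-dimethoxybenzaldehyde) | COc1cc(C=O)cc(OC)c1O | starting material
6 | 4-acetoxy-3,5-dimethoxybenzaldehyde (formed in the flask in step 3) | COc1cc(C=O)cc(OC)c1OC(C)=O | intermediate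
7 | acetic 2-[(6,8-dimethoxy-2-oxo-2H-chromen-7-yl)oxy]acetic anhydride (mixed anhydride, formed in the flask in step 3) | COc1cc2ccc(=O)oc2c(OC)c1OCC(=O)OC(C)=O | intermediate
8 | (Z)-3-(4-acetoxy-3,5-dimethoxyphenyl)-2-[(6,8-dimethoxy-2-oxo-2H-chromen-7-yl)oxy]acrylic acid (carboxyl trans to aryl) | OC(=O)/C(Oc1c(OC)cc2ccc(=O)oc2c1OC)=C/c1cc(OC)c(OC(C)=O)c(OC)c1 | intermediate
9 | (E)-3-(4-acetoxy-3,5-dimethoxyphenyl)-2-[(6,8-dimethoxy-2-oxo-2H-chromen-7-yl)oxy]acrylic acid (carboxyl cis to aryl, photoisomer formed in the flask in step 4) | OC(=O)/C(Oc1c(OC)cc2ccc(=O)oc2c1OC)=C\c1cc(OC)c(OC(C)=O)c(OC)c1 | intermediate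
10 | 7-acetoxy-3-[(6,8-dimethoxy-2-oxo-2H-chromen-7-yl)oxy]-6,8-dimethoxy-2H-chromen-2-one | COc1cc2cc(Oc3c(OC)cc4ccc(=O)oc4c3OC)c(=O)oc2c(OC)c1OC(C)=O | intermediate
11 | 7-hydroxy-3-[(6,8-dimethoxy-2-oxo-2H-chromen-7-yl)oxy]-6,8-dimethoxy-2H-chromen-2-one | COc1cc2cc(Oc3c(OC)cc4ccc(=O)oc4c3OC)c(=O)oc2c(OC)c1O | target

Total step count: 5
Longest linear sequence: 5 steps (1 → 3 → 4 → 8 → 10 → 11)

Steps most likely to fail

1. Step 4. The electron-rich enol ether alkene may be cleaved oxidatively by singlet oxygen or superoxide. Back electron transfer may also outrun carboxylate attack, so that the two alkene isomers only interconvert. Fallback: the pyranone ring of unit A would be built by a Perkin–Oglialoro annulation on a salicylaldehyde instead of by C–H lactonization. The fallback sets out from syringaldehyde 5 and acid 4. Bromination of 5 (Br2, AcOH, rt) at one of its two equivalent free ring positions should give 2-bromo-4-hydroxy-3,5-dimethoxybenzaldehyde F1. Copper-catalysed hydroxylation of the aryl bromide (CuI, 1,10-phenanthroline, KOH, DMSO/H2O, 100 °C, then dilute acid) should give 2,4-dihydroxy-3,5-dimethoxybenzaldehyde F2. Heating F2 with 4 in Ac2O/Et3N should condense the activated methylene with the aldehyde, lactonize onto the ortho phenol and acetylate the para phenol, and so come back to the route at 10.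

2. Step 3. Enolization and condensation of the alpha-aryloxy acid with a hindered, electron-rich aldehyde may be sluggish, and the product acrylic acid may decarboxylate on prolonged heating. Fallback: the alkene would be made by carbenoid O–H insertion followed by Horner–Wadsworth–Emmons olefination, setting out from isofraxidin 1. Diazo transfer to commercial tert-butyl diethylphosphonoacetate (4-acetamidobenzenesulfonyl azide, DBU, MeCN) should give tert-butyl 2-diazo-2-(diethoxyphosphoryl)acetate F3. O–H insertion of its carbenoid into the phenol of 1 (Rh2(OAc)4, toluene, 80 °C) should give racemic tert-butyl 2-(diethoxyphosphoryl)-2-[(6,8-dimethoxy-2-oxo-2H-chromen-7-yl)oxy]acetate F4. Olefination of separately prepared aldehyde 6 (from 5, Ac2O, pyridine) with F4 under LiCl/DBU in MeCN should give tert-butyl 3-(4-acetoxy-3,5-dimethoxyphenyl)-2-[(6,8-dimethoxy-2-oxo-2H-chromen-7-yl)oxy]acrylate F5, expected as a mixture of alkene isomers. TFA in CH2Cl2 would then cleave the ester and come back to the route at 8; any 9 formed alongside is equally usable in step 4.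

3. Step 1. The phenoxide is flanked by two methoxy groups and is attenuated by conjugation with the lactone, so O-alkylation may be slow, and long heating with carbonate could open the lactone. Fallback: the ether would be formed by a Mitsunobu reaction, which activates the alcohol partner instead of relying on the nucleophilicity of the phenoxide. It sets out from 1 with commercial tert-butyl glycolate (PPh3, DIAD, THF, 0 °C to rt) and comes back to the route at 3 without any new intermediate.

Further compounds
F1 | step 4 | 2-bromo-4-hydroxy-3,5-dimethoxybenzaldehyde | COc1cc(C=O)c(Br)c(OC)c1O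
F2 | step 4 | 2,4-dihydroxy-3,5-dimethoxybenzaldehyde | COc1cc(C=O)c(O)c(OC)c1O
F3 | step 3 | tert-butyl 2-diazo-2-(diethoxyphosphoryl)acetate | CCOP(=O)(OCC)C(=[N+]=[N-])C(=O)OC(C)(C)C
F4 | step 3 | racemic tert-butyl 2-(diethoxyphosphoryl)-2-[(6,8-dimethoxy-2-oxo-2H-chromen-7-yl)oxy]acetate | CCOP(=O)(OCC)C(Oc1c(OC)cc2ccc(=O)oc2c1OC)C(=O)OC(C)(C)C
F5 | step 3 | tert-butyl 3-(4-acetoxy-3,5-dimethoxyphenyl)-2-[(6,8-dimethoxy-2-oxo-2H-chromen-7-yl)oxy]acrylate (mixture of alkene isomers, Z isomer drawn) | CC(C)(C)OC(=O)/C(Oc1c(OC)cc2ccc(=O)oc2c1OC)=C/c1cc(OC)c(OC(C)=O)c(OC)c1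
F0 | step 1 | none | none
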